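**Retrosynthetic overview**
Target: (3R)-6,8-dihydroxy-3-[(6S)-6-hydroxyundecyl]isochroman-1-one. Ring A (the resorcinol benzene ring) is bought; ring B (the lactone C1, O2, C3, C4, C4a, C8a) is the only ring made.
Late disconnections: global hydrogenation/hydrogenolysis, then the side-chain C4'=C5' bond by cross-metathesis with (S)-oct-1-en-3-ol, which supplies C6'.
Key disconnection: C4–C4a of ring B, closed by a nickel-catalysed reductive aryl–alkyl coupling inside a β-bromoalkyl 2-bromobenzoate that is assembled in the same flask from an aroyl bromide and (R)-2-(pent-4-en-1-yl)oxirane (C3 from (R)-epichlorohydrin).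
Enabling feature: the unit O2–C3(stereocentre)–C4H2 is what a terminal epoxide leaves when bromide opens it at CH2 and the oxygen is acylated, and C4a is the only carbon ortho to C1 that carries no oxygen (C8 bears O), so one bromine there allows a single six-membered closure.
Ring order: ring A present from the start, ring B closed in step 6.

Key step: step 6

Assumption: compounds 1, 5, 6 (as a THF solution) and 11 are purchased, and 5 and 11 are taken as enantiopure because they are the only sources of C3 and C6'.

Step 1
Reactants: 1 1,3-bis(benzyloxy)-5-bromobenzene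
Product: 2 2,4-bis(benzyloxy)-6-bromobenzaldehyde
Conditions: POCl3 (1.5 equiv), DMF, 0 to 80 °C; then aq NaOAc
Reagents that add atoms: N,N-dimethylformamide, CN(C)C=O; water, O
Why: Vilsmeier–Haack formylation should go to the position ortho to bromine, which is para to one benzyloxy group and ortho to the other, in preference to the more hindered position between the two benzyloxy groups.

Step 2
Reactants: 2 2,4-bis(benzyloxy)-6-bromobenzaldehyde
Product: 3 2,4-bis(benzyloxy)-6-bromobenzoic acid
Conditions: NaClO2, NaH2PO4, 2-methyl-2-butene, t-BuOH/THF/H2O, 0 °C to rt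
Reagents that add atoms: sodium chlorite, [Na+].[O-]Cl=O
Why: Pinnick oxidation should convert the aldehyde into the acid without touching the aryl bromide or the benzyl ethers, the alkene scavenging the hypochlorous acid that would otherwise chlorinate the electron-rich ring.

Step 3
Reactants: 3 2,4-bis(benzyloxy)-6-bromobenzoic acid
Product: 4 2,4-bis(benzyloxy)-6-bromobenzoyl bromide
Conditions: NaH (1.0 equiv), THF, 0 °C; then (COBr)2 (1.1 equiv), DMF (cat.), CH2Cl2, 0 °C to rt; evaporate, use crude
Reagents that add atoms: oxalyl bromide, O=C(Br)C(=O)Br
Why: Acyl halide formation from the sodium carboxylate with oxalyl bromide under DMF catalysis releases no HBr, which should keep the benzyl ethers intact.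

Step 4
Reactants: 5 (R)-epichlorohydrin; 6 but-3-en-1-ylmagnesium bromide
Product: 7 (R)-1-chlorohept-6-en-2-ol
Conditions: CuI (10 mol%), THF, −40 to −20 °C; then 1 M HCl
Reagents that add atoms: none
Why: Copper-catalysed Grignard opening of the epoxide at its unsubstituted CH2 (SN2, chloride untouched at low temperature) breaks no bond at the stereocentre, so (R)-5 should give (R)-7.

Step 5
Reactants: 7 (R)-1-chlorohept-6-en-2-ol
Product: 8 (R)-2-(pent-4-en-1-yl)oxirane
Conditions: NaOH (powder, 2 equiv), Et2O, rt
Reagents that add atoms: none
Why: Intramolecular Williamson etherification (alkoxide displaces the primary chloride) closes the new epoxide without touching the stereocentre, which stays R.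

Step 6
Reactants: 8 (R)-2-(pent-4-en-1-yl)oxirane; 4 2,4-bis(benzyloxy)-6-bromobenzoyl bromide
Product: 10 (R)-6,8-bis(benzyloxy)-3-(pent-4-en-1-yl)isochroman-1-one, via bromo ester 9 (not isolated)
Conditions: i) Bu4NBr (5 mol%), toluene, 0 °C to rt; ii) NiBr2(MeOCH2CH2OMe) (10 mol%), 4,4'-di-tert-butyl-2,2'-bipyridine (12 mol%), NaI (25 mol%), Mn powder (3 equiv), DMA (0.02 M), 60 °C
Reagents that add atoms: none
Why: In stage i bromide opens the epoxide of 8, activated on oxygen by the aroyl bromide, at its CH2 carbon and the oxygen ends up acylated (halide-catalysed acylative epoxide opening), which gives the β-bromoalkyl ester 9 with the C3–O bond untouched. In stage ii bipyridine-ligated zerovalent nickel inserts into the aryl C–Br bond ortho to the ester, the primary C4–Br (C4–I after exchange with NaI) is turned into a C4 radical by halogen abstraction, the radical is captured by the arylnickel, and reductive elimination from trivalent nickel forms C4–C4a while Mn returns the nickel to its low-valent state. The closest known reaction type is the nickel-catalysed reductive cross-electrophile coupling of aryl bromides with primary alkyl bromides, used here in its ring-forming intramolecular mode. Ring B closes as a six-membered lactone by C(sp2)–C(sp3) reductive elimination from a seven-membered aryl(alkyl)nickelacycle in which the O-alkyl group has rotated to the side of the aryl ring, as it is in the lactone. No stereocentre is created: C3 is carried over from (R)-epichlorohydrin with retention, because no bond to C3 is broken and the radical sits on C4. The step needs bromide attack at CH2 and not at CH of the epoxide (primary versus secondary SN2 on an alkyl epoxide), ring closure ahead of intermolecular coupling (0.02 M), and a single aryl site, which the substrate secures because C4a is the only halogenated ring carbon and the other ortho position C8 carries a benzyloxy group.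

Step 7
Reactants: 10 (R)-6,8-bis(benzyloxy)-3-(pent-4-en-1-yl)isochroman-1-one; 11 (S)-oct-1-en-3-ol (3 equiv)
Product: 12 (R)-6,8-bis(benzyloxy)-3-[(S,E)-6-hydroxyundec-4-en-1-yl]isochroman-1-one
Conditions: second-generation Grubbs catalyst (5 mol%), CH2Cl2, 40 °C
Reagents that add atoms: none
Why: Olefin cross-metathesis between a terminal alkene that dimerises readily and a secondary allylic alcohol that dimerises slowly should favour the E cross-product, C6' comes unchanged from 11, and the alkene geometry is irrelevant because the double bond is hydrogenated next.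

Step 8
Reactants: 12 (R)-6,8-bis(benzyloxy)-3-[(S,E)-6-hydroxyundec-4-en-1-yl]isochroman-1-one
Product: 13 (R)-6,8-dihydroxy-3-[(S)-6-hydroxyundecyl]isochroman-1-one
Conditions: H2 (1 atm), 10% Pd/C, EtOAc, rt
Reagents that add atoms: none
Why: Catalytic hydrogenation should saturate the disubstituted alkene and hydrogenolyse both aryl benzyl ethers in one operation, while the lactone and the two stereocentres, neither of which is benzylic, are left alone.

**Compound list**
1 | 1,3-bis(benzyloxy)-5-bromobenzene | Brc1cc(OCc2ccccc2)cc(OCc2ccccc2)c1 | starting material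
2 | 2,4-bis(benzyloxy)-6-bromobenzaldehyde | O=Cc1c(Br)cc(OCc2ccccc2)cc1OCc1ccccc1 | intermediate
3 | 2,4-bis(benzyloxy)-6-bromobenzoic acid | OC(=O)c1c(Br)cc(OCc2ccccc2)cc1OCc1ccccc1 | intermediate
4 | 2,4-bis(benzyloxy)-6-bromobenzoyl bromide | BrC(=O)c1c(Br)cc(OCc2ccccc2)cc1OCc1ccccc1 | intermediate
5 | (R)-epichlorohydrin, (R)-2-(chloromethyl)oxirane | ClC[C@H]1CO1 | starting material
6 | but-3-en-1-ylmagnesium bromide | C=CCC[Mg]Br | starting material
7 | (R)-1-chlorohept-6-en-2-ol | ClC[C@H](O)CCCC=C | intermediate
8 | (R)-2-(pent-4-en-1-yl)oxirane | C=CCCC[C@@H]1CO1 | intermediate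
9 | (R)-1-bromohept-6-en-2-yl 2,4-bis(benzyloxy)-6-bromobenzoate (not isolated) | C=CCCC[C@H](CBr)OC(=O)c1c(Br)cc(OCc2ccccc2)cc1OCc1ccccc1 | intermediate
10 | (R)-6,8-bis(benzyloxy)-3-(pent-4-en-1-yl)isochroman-1-one | C=CCCC[C@@H]1Cc2cc(OCc3ccccc3)cc(OCc3ccccc3)c2C(=O)O1 | intermediate
11 | (S)-oct-1-en-3-ol | C=C[C@@H](O)CCCCC | starting material
12 | (R)-6,8-bis(benzyloxy)-3-[(S,E)-6-hydroxyundec-4-en-1-yl]isochroman-1-one | CCCCC[C@H](O)/C=C/CCC[C@@H]1Cc2cc(OCc3ccccc3)cc(OCc3ccccc3)c2C(=O)O1 | intermediate
13 | (R)-6,8-dihydroxy-3-[(S)-6-hydroxyundecyl]isochroman-1-one | CCCCC[C@H](O)CCCCC[C@@H]1Cc2cc(O)cc(O)c2C(=O)O1 | target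

Total step count: 8. Longest linear sequence: 6 steps (steps 1, 2, 3, 6, 7, 8; the epoxide branch, steps 4 and 5, joins at step 6).

**Steps most likely to fail**

Step 6. What may go wrong: intermolecular aryl–alkyl coupling to oligomers outrunning ring closure, simple reduction of either C–Br bond, or opening of the epoxide at its substituted carbon in stage i. The fallback makes C4–C4a by polar organolithium chemistry and closes ring B by lactonisation instead. Acid 3 is treated with n-BuLi (2.1 equiv, THF, −78 °C; deprotonation, then bromine–lithium exchange). The dilithio species opens epoxide 8 at its CH2 in the presence of BF3·OEt2 to give 2,4-bis(benzyloxy)-6-[(R)-2-hydroxyhept-6-en-1-yl]benzoic acid F1, with C3 again untouched. F1 is lactonised with TsOH (cat.) in toluene. This fallback sets out from 3 and 8 and comes back to the route at 10.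

Step 8. What may go wrong: palladium-hydride isomerisation of the allylic alcohol to a saturated ketone, or hydrogenolysis of the allylic C–O bond, competing with plain saturation. The fallback separates the two tasks so that no allylic alcohol ever meets palladium. From 12, the C=C is first reduced without a metal by diimide (2-nitrobenzenesulfonyl hydrazide, Et3N, CH2Cl2, rt) to (R)-6,8-bis(benzyloxy)-3-[(S)-6-hydroxyundecyl]isochroman-1-one F2. The benzyl ethers of F2 are then removed (H2, 10% Pd/C, EtOAc). This fallback sets out from 12 and comes back at 13.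

Step 7. What may go wrong: homodimerisation of 10, double-bond migration, or ruthenium-hydride redox isomerisation of the allylic alcohol partner eroding the cross-product. The fallback sets C6' by reagent control instead of taking it from 11. From 10, cross-metathesis with oct-1-en-3-one (an electron-poor partner that does not self-couple; second-generation Grubbs catalyst, CH2Cl2, 40 °C) should give the enone (R,E)-6,8-bis(benzyloxy)-3-(6-oxoundec-4-en-1-yl)isochroman-1-one F3. Corey–Bakshi–Shibata reduction of F3 ((R)-2-methyl-CBS-oxazaborolidine, catecholborane, toluene, −78 °C) should then deliver the (S)-allylic alcohol. This fallback sets out from 10 and comes back at 12.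

**Further compounds**
F1 | step 6 | 2,4-bis(benzyloxy)-6-[(R)-2-hydroxyhept-6-en-1-yl]benzoic acid | C=CCCC[C@@H](O)Cc1cc(OCc2ccccc2)cc(OCc2ccccc2)c1C(=O)O
F2 | step 8 | (R)-6,8-bis(benzyloxy)-3-[(S)-6-hydroxyundecyl]isochroman-1-one | CCCCC[C@H](O)CCCCC[C@@H]1Cc2cc(OCc3ccccc3)cc(OCc3ccccc3)c2C(=O)O1
F3 | step 7 | (R,E)-6,8-bis(benzyloxy)-3-(6-oxoundec-4-en-1-yl)isochroman-1-one | CCCCCC(=O)/C=C/CCC[C@@H]1Cc2cc(OCc3ccccc3)cc(OCc3ccccc3)c2C(=O)O1
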